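**Retrosynthetic overview**
1. 22 ⇐ 21 (desilylation) ⇐ vinyl-decalin 15 + (tributylstannyl)methyl 3,3-dibromoacrylate 18: one pot, B-alkyl Suzuki–Miyaura coupling (C12–C13), then intramolecular Stille coupling (C13–C16), which closes the furanone ring last.
2. Feature used: in the furanone ring (O–C15(=O)–C14H=C13–C16H2) the ring oxygen carries only the C16 methylene, and C13 carries exactly two carbon substituents, C12 trans and C16 cis to C15. C13 can therefore start as the CBr2 carbon of an acrylate whose ester oxygen already holds C16 as CH2SnBu3.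
3. 15 ⇐ bridged δ-lactone 8 (O2–C11(=O)–C9, possible because O2 and C9 are cis on ring A). The bridge enforces the cis A/B fusion, so hydroboration of C5=C6 sets H-5 β; DIBAL-H/Wittig turns C11 into the C11=C12 vinyl group; C6 is corrected by oxidation/reduction on the opened cis-decalin.
4. 8 ⇐ intramolecular Diels–Alder reaction of dienyl ynoate 7 (ring B and the temporary lactone ring in one step; C2 → C10 relay) ⇐ (4R,6R)-actinol 4 (chiral pool: C1–C5, C10, C18–C20 and the C2 carbinol) + ynoic acid 3.
5. Order of ring formation: ring A bought; ring B together with the temporary lactone (step 5); furanone (step 13).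

Key step: step 13

Numbering: labdane numbering (C1–C20) is used for all decalin compounds; β is the face of the C10 methyl (C20).
Remark: the given descriptors are read as (2S,5R,6S,10S), i.e. 2-OH and 6-OH α, H-5 and C20 β, a cis-fused decalin; the route is built for this isomer.
Assumption: compounds 1, 4, 16 and 17 are taken as commercially available.

**Route**

Step 1
Reactants: 1 tert-butyl(diphenyl)(prop-2-yn-1-yloxy)silane
Product: 3 4-[(tert-butyldiphenylsilyl)oxy]but-2-ynoic acid, via lithium acetylide 2 (not isolated)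
Conditions: n-BuLi, THF, −78 °C; CO2 (g); aq. HCl work-up
Reagents that add atoms: carbon dioxide, O=C=O
Why: Carboxylation of the lithium acetylide should give the ynoic acid that carries C8, C9, C11 and C17 of the target.

Step 2
Reactants: 3 4-[(tert-butyldiphenylsilyl)oxy]but-2-ynoic acid; 4 (4R,6R)-4-hydroxy-2,2,6-trimethylcyclohexan-1-one (actinol)
Product: 5 (1R,5R)-3,3,5-trimethyl-4-oxocyclohexyl 4-[(tert-butyldiphenylsilyl)oxy]but-2-ynoate
Conditions: DCC, DMAP (5 mol %), CH2Cl2, 0 °C → rt
Reagents that add atoms: none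
Why: Steglich esterification of the unhindered secondary alcohol installs the tether with retention at the carbinol carbon (future C2), which a Mitsunobu coupling would invert.

Step 3
Reactants: 5 (1R,5R)-3,3,5-trimethyl-4-oxocyclohexyl 4-[(tert-butyldiphenylsilyl)oxy]but-2-ynoate
Product: 6 (1R)-3,5,5-trimethyl-4-{[(trifluoromethyl)sulfonyl]oxy}cyclohex-3-en-1-yl 4-[(tert-butyldiphenylsilyl)oxy]but-2-ynoate
Conditions: Tf2O, 2,6-di-tert-butyl-4-methylpyridine, CH2Cl2, 0 °C → rt
Reagents that add atoms: trifluoromethanesulfonic anhydride, O=S(=O)(OS(=O)(=O)C(F)(F)F)C(F)(F)F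
Why: Enol triflate formation with a non-nucleophilic pyridine base can only go toward the single enolisable α-carbon (future C10) and avoids amide bases that would attack the ynoate.

Step 4
Reactants: 6 (1R)-3,5,5-trimethyl-4-{[(trifluoromethyl)sulfonyl]oxy}cyclohex-3-en-1-yl 4-[(tert-butyldiphenylsilyl)oxy]but-2-ynoate
Product: 7 (1R)-4-ethenyl-3,5,5-trimethylcyclohex-3-en-1-yl 4-[(tert-butyldiphenylsilyl)oxy]but-2-ynoate
Conditions: tributyl(vinyl)stannane, Pd(PPh3)4 (5 mol %), LiCl, THF, 60 °C
Reagents that add atoms: tributyl(vinyl)stannane, C=C[Sn](CCCC)(CCCC)CCCC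
Why: Stille coupling of the hindered cyclohexenyl triflate is neutral, tolerates the ynoate, adds C6 and C7 and completes the 1-vinylcyclohexene diene.

Step 5
Reactants: 7 (1R)-4-ethenyl-3,5,5-trimethylcyclohex-3-en-1-yl 4-[(tert-butyldiphenylsilyl)oxy]but-2-ynoate
Product: 8 tricyclic 2α,11-lactone: cis-precursor decalin-5,8-diene (C5=C6, C8=C9) with 4,4-dimethyl, 10β-methyl, CH2OTBDPS on C8 and a C9–C11(=O)–O–C2 bridge on the α-face
Conditions: toluene (high dilution), BHT, 140 °C, sealed tube
Reagents that add atoms: none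
Why: The ester-tethered intramolecular Diels–Alder reaction closes ring B (C10–C9, C7–C8) and the six-membered lactone ring; the O–C(=O) tether from the axial C2 oxygen can reach only the α-face of C10, so the C2 stereocentre sets C10 (C9 cis to O2, C20 β), and the tether plus the polarity match (C7 to the ynoate β-carbon C8) fix the regiochemistry.

Step 6
Reactants: 8 tricyclic 2α,11-lactone
Product: 10 6β-hydroxy-5β-H lactone, via C6 borane 9 (not isolated)
Conditions: BH3·THF, THF, 0 °C → rt; then 30 % H2O2, aq. NaOAc, 0 °C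
Reagents that add atoms: hydrogen peroxide, OO
Why: Hydroboration–oxidation puts boron on the less substituted C6 and hydrogen on C5 by syn addition from the β-face, the only face whose adduct keeps the A/B fusion cis as the O2–C11 bridge demands (a trans fusion would need C9 and C6 anti across C10–C5); this sets C5 (H β), the 6β-hydroxyl is provisional, and the lactone-conjugated C8=C9 bond is inert to borane.

Step 7
Reactants: 10 6β-hydroxy-5β-H lactone
Product: 11 lactol (C11 hemiacetal, anomer mixture) with 6β-OH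
Conditions: DIBAL-H (3 equiv), CH2Cl2, −78 °C; Rochelle salt work-up
Reagents that add atoms: none
Why: DIBAL-H half-reduction of the lactone to the lactol brings C11 to the aldehyde level, the low-temperature aluminium acetal preventing over-reduction.

Step 8
Reactants: 11 lactol with 6β-OH
Product: 12 9-ethenyl cis-decalin-2α,6β-diol (5β-H, 10β-CH3, C8=C9, CH2OTBDPS on C8)
Conditions: Ph3PCH3Br, KOtBu, THF, 0 °C → rt
Reagents that add atoms: methyltriphenylphosphonium bromide, C[P+](c1ccccc1)(c1ccccc1)c1ccccc1.[Br-]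
Why: Wittig methylenation of the lactol through its open hydroxy-enal form adds C12, removes the temporary bridge and frees the 2α-hydroxyl; excess ylide tolerates the alkoxides.

Step 9
Reactants: 12 9-ethenyl cis-decalin-2α,6β-diol
Product: 13 2-O-TBS ether of 12
Conditions: TBSCl (1.1 equiv), imidazole, DMF, 0 °C
Reagents that add atoms: tert-butyldimethylsilyl chloride, C[Si](C)(Cl)C(C)(C)C
Why: Silyl ether formation should select the unhindered equatorial C2 hydroxyl over the C6 hydroxyl, which sits next to C5 and its two quaternary neighbours.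

Step 10
Reactants: 13 2-O-TBS ether of 12
Product: 14 cis-fused 6-ketone (5β-H)
Conditions: Dess–Martin periodinane, NaHCO3, CH2Cl2, 0 °C → rt; used crude
Reagents that add atoms: none
Why: Dess–Martin oxidation under buffered, non-enolising conditions erases the provisional C6 configuration without epimerising C5 or moving the C8=C9 bond.

Step 11
Reactants: 14 cis-fused 6-ketone
Product: 15 9-ethenyl-2α-(TBS-oxy)-cis-decalin-6α-ol (5β-H, 10β-CH3, CH2OTBDPS on C8)
Conditions: L-Selectride, THF, −78 °C; aq. NH4Cl
Reagents that add atoms: none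
Why: Hydride reduction of the opened cis-decalin ketone should occur from the convex β-face, because the ring-A methylene C1 is axial on ring B and 1,3 to C6 on the α-face, giving the 6α-alcohol (substrate control from C5 and C10).

Step 12
Reactants: 16 3,3-dibromoprop-2-enoic acid; 17 tributyl(iodomethyl)stannane
Product: 18 (tributylstannyl)methyl 3,3-dibromoprop-2-enoate
Conditions: Cs2CO3, DMF, rt
Reagents that add atoms: none
Why: SN2 O-alkylation of the caesium carboxylate by the iodomethylstannane gives the linchpin ester; the carboxylate does not attack the dibromo-olefin.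

Step 13
Reactants: 15 9-ethenyl-2α-(TBS-oxy)-cis-decalin-6α-ol; 18 (tributylstannyl)methyl 3,3-dibromoprop-2-enoate
Product: 21 2-O-TBS 17-O-TBDPS ether of the target, via B-alkyl-9-BBN 19 (not isolated), via (Z)-bromoenoate 20 (not isolated)
Conditions: 9-BBN (1.5 equiv), THF, rt; then 18, Pd(dppf)Cl2 (5 mol %), AsPh3, Cs2CO3, DMF/H2O, rt; then CuI (20 mol %), 65 °C
Reagents that add atoms: none
Why: 9-BBN adds only to the terminal C11=C12 alkene (boron at C12) to give 19; Pd(0) then inserts into the C13–Br bond of 18 that is trans to the ester (cis to H, the less hindered one, as in trans-selective mono-couplings of 1,1-dibromoalkenes), and B-alkyl Suzuki–Miyaura transfer forges C12–C13, leaving in 20 exactly the bromide that is cis to the ester. A second oxidative addition at this C13–Br bond, copper-assisted intramolecular Sn→Pd transfer of the ester-bound CH2 and reductive elimination from the six-membered oxapalladacycle (Pd–C13=C14–C15(=O)–O–C16) form C13–C16 and close the furanone. The closest known reactions are the Stille hydroxymethylation of (Z)-β-halo- or β-triflyloxy-enoates with Bu3SnCH2OH (the products then lactonise) and intramolecular Stille ring closures. The five-membered ring is closed by C(sp2)–C(sp3) reductive elimination, a connection that would be 5-endo for a radical or anion and therefore needs the metal template; no stereocentre is formed and the ring fixes the C13=C14 geometry. The selectivities needed are terminal over tetrasubstituted alkene (9-BBN sterics), trans- before cis-bromide (sterics), and B-alkyl before Sn–CH2 transfer (the α-oxy sp3 stannane transfers only with CuI and heat and cannot reach Pd while Pd sits trans to the ester).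

Step 14
Reactants: 21 2-O-TBS 17-O-TBDPS ether of the target
Product: 22 target, (2S,5R,6S,10S)-configured 2α,6α,17-triol 15,16-olide
Conditions: TBAF, AcOH, THF, rt → 40 °C
Reagents that add atoms: none
Why: Fluoride-mediated desilylation removes the TBS and TBDPS ethers, with acetic acid buffering to protect the base-sensitive butenolide; no stereocentre is touched.

**Compound list**
1 | tert-butyl(diphenyl)(prop-2-yn-1-yloxy)silane | C#CCO[Si](c1ccccc1)(c1ccccc1)C(C)(C)C | starting material
2 | lithium acetylide of 1 | [Li]C#CCO[Si](c1ccccc1)(c1ccccc1)C(C)(C)C | intermediate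
3 | 4-[(tert-butyldiphenylsilyl)oxy]but-2-ynoic acid | OC(=O)C#CCO[Si](c1ccccc1)(c1ccccc1)C(C)(C)C | intermediate
4 | (4R,6R)-4-hydroxy-2,2,6-trimethylcyclohexan-1-one (actinol) | CC1(C)C[C@H](O)C[C@@H](C)C1=O | starting material
5 | (1R,5R)-3,3,5-trimethyl-4-oxocyclohexyl 4-[(tert-butyldiphenylsilyl)oxy]but-2-ynoate | CC1(C)C[C@H](OC(=O)C#CCO[Si](c2ccccc2)(c2ccccc2)C(C)(C)C)C[C@@H](C)C1=O | intermediate
6 | (1R)-3,5,5-trimethyl-4-{[(trifluoromethyl)sulfonyl]oxy}cyclohex-3-en-1-yl 4-[(tert-butyldiphenylsilyl)oxy]but-2-ynoate | CC1(C)C[C@H](OC(=O)C#CCO[Si](c2ccccc2)(c2ccccc2)C(C)(C)C)CC(C)=C1OS(=O)(=O)C(F)(F)F | intermediate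
7 | (1R)-4-ethenyl-3,5,5-trimethylcyclohex-3-en-1-yl 4-[(tert-butyldiphenylsilyl)oxy]but-2-ynoate | CC1(C)C[C@H](OC(=O)C#CCO[Si](c2ccccc2)(c2ccccc2)C(C)(C)C)CC(C)=C1C=C | intermediate
8 | tricyclic 2α,11-lactone: decalin-5,8-diene, 4,4-dimethyl, 10β-methyl, CH2OTBDPS on C8, C9–C11(=O)–O–C2 bridge (α) | CC1(C)C[C@H]3C[C@]2(C)C(C(=O)O3)=C(CO[Si](c4ccccc4)(c4ccccc4)C(C)(C)C)CC=C12 | intermediate
9 | C6 borane: lactone of 8 with C5=C6 saturated, 5β-H, 6β-BH2 | CC1(C)C[C@H]3C[C@]2(C)C(C(=O)O3)=C(CO[Si](c4ccccc4)(c4ccccc4)C(C)(C)C)C[C@@H](B)[C@H]12 | intermediate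
10 | 6β-hydroxy-5β-H lactone (cis-fused, C8=C9) | CC1(C)C[C@H]3C[C@]2(C)C(C(=O)O3)=C(CO[Si](c4ccccc4)(c4ccccc4)C(C)(C)C)C[C@@H](O)[C@H]12 | intermediate
11 | lactol of 10 (C11 hemiacetal, anomer mixture; in equilibrium with the open hydroxy-enal) | CC1(C)C[C@H]3C[C@]2(C)C(C(O)O3)=C(CO[Si](c4ccccc4)(c4ccccc4)C(C)(C)C)C[C@@H](O)[C@H]12 | intermediate
12 | 9-ethenyl cis-decalin-2α,6β-diol (5β-H, 10β-CH3, C8=C9, CH2OTBDPS on C8) | CC1(C)C[C@H](O)C[C@]2(C)C(C=C)=C(CO[Si](c3ccccc3)(c3ccccc3)C(C)(C)C)C[C@@H](O)[C@H]12 | intermediate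
13 | 2-O-TBS ether of 12 (6β-OH free) | CC1(C)C[C@H](O[Si](C)(C)C(C)(C)C)C[C@]2(C)C(C=C)=C(CO[Si](c3ccccc3)(c3ccccc3)C(C)(C)C)C[C@@H](O)[C@H]12 | intermediate
14 | cis-fused 6-ketone (5β-H) from 13 | CC1(C)C[C@H](O[Si](C)(C)C(C)(C)C)C[C@]2(C)C(C=C)=C(CO[Si](c3ccccc3)(c3ccccc3)C(C)(C)C)CC(=O)[C@H]12 | intermediate
15 | 9-ethenyl-2α-(TBS-oxy)-cis-decalin-6α-ol (5β-H, 10β-CH3, CH2OTBDPS on C8) | CC1(C)C[C@H](O[Si](C)(C)C(C)(C)C)C[C@]2(C)C(C=C)=C(CO[Si](c3ccccc3)(c3ccccc3)C(C)(C)C)C[C@H](O)[C@H]12 | intermediate
16 | 3,3-dibromoprop-2-enoic acid | OC(=O)C=C(Br)Br | starting material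
17 | tributyl(iodomethyl)stannane | CCCC[Sn](CCCC)(CCCC)CI | starting material
18 | (tributylstannyl)methyl 3,3-dibromoprop-2-enoate | CCCC[Sn](CCCC)(CCCC)COC(=O)C=C(Br)Br | intermediate
19 | B-alkyl-9-BBN: 15 with C11H2–C12H2–B(9-BBN) in place of the vinyl group | CC1(C)C[C@H](O[Si](C)(C)C(C)(C)C)C[C@]2(C)C(CCB3C4CCCC3CCC4)=C(CO[Si](c3ccccc3)(c3ccccc3)C(C)(C)C)C[C@H](O)[C@H]12 | intermediate
20 | (tributylstannyl)methyl (Z)-3-bromo-5-(decalin-9-yl)pent-2-enoate (Br cis to the ester; decalin as in 15) | CC1(C)C[C@H](O[Si](C)(C)C(C)(C)C)C[C@]2(C)C(CC/C(Br)=C/C(=O)OC[Sn](CCCC)(CCCC)CCCC)=C(CO[Si](c3ccccc3)(c3ccccc3)C(C)(C)C)C[C@H](O)[C@H]12 | intermediate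
21 | 2-O-TBS 17-O-TBDPS ether of the target | CC1(C)C[C@H](O[Si](C)(C)C(C)(C)C)C[C@]2(C)C(CCC3=CC(=O)OC3)=C(CO[Si](c3ccccc3)(c3ccccc3)C(C)(C)C)C[C@H](O)[C@H]12 | intermediate
22 | target, (2S,5R,6S,10S) | CC1(C)C[C@H](O)C[C@]2(C)C(CCC3=CC(=O)OC3)=C(CO)C[C@H](O)[C@H]12 | target

**Step count**
Total: 14 steps. Longest linear sequence: 13 steps (steps 1–11, 13, 14, starting from 1).

**Steps most likely to fail**

Step 13. The stannylmethyl ester may be hydrolysed or protodestannylated during the basic aqueous Suzuki stage, or the intramolecular Sn→Pd transfer may be too slow (the ester must reach its s-cis form), so that bromoenoate 20 is alkylated twice or reduced instead of cyclising. The fallback sets out from 15 and returns at 21. Borane 19 is made as before and coupled under the same Suzuki conditions with methyl 3,3-dibromoprop-2-enoate F1 (from 16 with MeI, K2CO3, DMF). This gives the isolable methyl (Z)-3-bromo-5-(decalin-9-yl)pent-2-enoate F2. Stille hydroxymethylation of F2 with commercial (tributylstannyl)methanol (Pd(PPh3)4, dioxane, 90 °C) forms the same C13–C16 bond intermolecularly, giving methyl (Z)-3-(hydroxymethyl)-5-(decalin-9-yl)pent-2-enoate F3, which should lactonise in the flask to 21.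

Step 5. The (Z)-methyl-substituted diene may undergo a thermal [1,5]-hydrogen shift from C20, and the cycloaddition through the bridged transition state (axial C2–O, s-cis ester) may be too slow at temperatures the substrate survives. The fallback sets out from 7 and returns at 8. The concerted thermal reaction is replaced by a rhodium(I)-catalysed stepwise [4+2] of the tethered diene–yne (cationic Rh(I)/cod, CH2Cl2 or DCE, 25–60 °C), which proceeds by oxidative cyclisation to a rhodacycle and reductive elimination, well below the temperature of the hydrogen shift. This fallback makes no new compound (F0).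

Step 6. Borane may reduce the strained lactone carbonyl in competition with a slow addition to the alkene, which is flanked by two quaternary carbons. The fallback sets out from 8 and returns at 10. mCPBA (CH2Cl2, NaHCO3, 0 °C) epoxidises C5=C6 from the β-face under the same ring constraint, leaving the electron-poor C8=C9 bond untouched, to give the 5β,6β-epoxy lactone F4. Titanocene(III)-mediated reductive epoxide opening (Cp2TiCl2, Zn, 1,4-cyclohexadiene, THF) then cleaves the tertiary C5–O bond homolytically. Hydrogen-atom transfer to the C5 radical can only give the lactone-enforced cis fusion, leaving the 6β-alcohol 10.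

**Further compounds**
F1 | step 13 | methyl 3,3-dibromoprop-2-enoate | COC(=O)C=C(Br)Br
F2 | step 13 | methyl (Z)-3-bromo-5-(decalin-9-yl)pent-2-enoate (decalin as in 15) | CC1(C)C[C@H](O[Si](C)(C)C(C)(C)C)C[C@]2(C)C(CC/C(Br)=C/C(=O)OC)=C(CO[Si](c3ccccc3)(c3ccccc3)C(C)(C)C)C[C@H](O)[C@H]12
F3 | step 13 | methyl (Z)-3-(hydroxymethyl)-5-(decalin-9-yl)pent-2-enoate (decalin as in 15) | CC1(C)C[C@H](O[Si](C)(C)C(C)(C)C)C[C@]2(C)C(CC/C(CO)=C/C(=O)OC)=C(CO[Si](c3ccccc3)(c3ccccc3)C(C)(C)C)C[C@H](O)[C@H]12
F0 | step 5 | none | none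
F4 | step 6 | 5β,6β-epoxide of lactone 8 | CC1(C)C[C@H]3C[C@]2(C)C(C(=O)O3)=C(CO[Si](c4ccccc4)(c4ccccc4)C(C)(C)C)C[C@H]4O[C@@]124
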